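**Plan**

1. Cuts, in order: (a) the C7–OH and C5′–OH bonds, since both tertiary carbinols come from exocyclic methylenes; (b) in one operation the C5a–C6 bond of the cyclohexane and the O1–C2 bond of the oxepane, which opens the perhydro-1-benzoxepine (O1, C2 = CMe2, C3 = CHOH, C5a = C–Me, C6 = CH–chain, C7, C9a = CH–O) to an acyclic 1,5-diepoxide carrying an enol silane; (c) the linker C=C (aldol condensation) between diepoxy-geranylacetone and a decalin acetaldehyde; (d) the decalin (primed atoms: C1′ chain, C2′=C3′, C5′ carbinol, C8′ CMe2) by a [4+2] cut into 4,4-dimethylcyclohexenone and a 2-siloxydiene.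
2. Forward: the cis-decalin (both rings of the eastern half) is made first by a Diels–Alder reaction, the chain is joined by aldol condensation, the oxepane and then the cyclohexane close in one cascade, and the two tertiary alcohols are installed last by a double hydration.
3. Enabling feature: C5a is a methyl-bearing quaternary ring-fusion carbon whose neighbour C9a carries the ring oxygen, and the gem-dimethyl ether carbon C2 lies 1,5 to it beside the C3 carbinol. This is the imprint of two trisubstituted epoxides of an (E)-geranyl chain, where the inner epoxide oxygen acts first as nucleophile (oxepane) and then as leaving group at C5a (cyclohexane).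
4. Stereochemistry: C3, C5a and C9a come from reagent-controlled Shi epoxidation (C5a with inversion in the cascade); C6 from the chair closure and equilibration α to the ketone; C1′, C4a′ and C8a′ from a catalytic enantioselective endo Diels–Alder reaction; C7 and C5′ from face-selective hydration of the exocyclic olefins.

Key step: step 11

Assumption: the facial sense of the chiral Lewis acid in step 3 is assigned from the usual enone–catalyst complex model; should the adduct prove antipodal, the catalyst from (R)-diphenylprolinol is used and nothing else changes.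
Abbreviation in names: Dec = (1S,4aS,8aS)-2,8,8-trimethyl-5-methylidene-1,4,4a,5,6,7,8,8a-octahydronaphthalen-1-yl (cis-fused, H-1, H-4a and H-8a on the same face).

**Route**

Step 1
Reactants: 1 4-chlorobutanoyl chloride; 2 trimethyl(vinyl)silane
Product: 3 6-chlorohex-1-en-3-one
Conditions: AlCl3, CH2Cl2, −78 to 0 °C; aq. NaHCO3 work-up
Reagents that add atoms: none
Why: Friedel–Crafts acylation of a vinylsilane (ipso substitution through the β-silyl cation) should give the vinyl ketone directly with the alkyl chloride inert; no stereocentre is formed.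

Step 2
Reactants: 3 6-chlorohex-1-en-3-one
Product: 4 (Z)-tert-butyl[(6-chlorohexa-1,3-dien-3-yl)oxy]dimethylsilane
Conditions: TBSOTf, Et3N, Et2O, 0 °C
Reagents that add atoms: tert-butyldimethylsilyl trifluoromethanesulfonate, CC(C)(C)[Si](C)(C)OS(=O)(=O)C(F)(F)F
Why: Soft enolisation with O-silylation can only go toward the single α-methylene group and should give mainly the Z enol ether (chloroethyl group "outside"), the geometry the endo adduct needs.

Step 3
Reactants: 4 (Z)-tert-butyl[(6-chlorohexa-1,3-dien-3-yl)oxy]dimethylsilane; 5 4,4-dimethylcyclohex-2-en-1-one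
Product: 6 (4aR,5S,8aS)-6-[(tert-butyldimethylsilyl)oxy]-5-(2-chloroethyl)-4,4-dimethyl-3,4,4a,5,8,8a-hexahydronaphthalen-1(2H)-one
Conditions: oxazaborolidine from (S)-α,α-diphenylprolinol and o-tolylboronic acid (20 mol%), AlBr3 (16 mol%), CH2Cl2, −40 to −20 °C
Reagents that add atoms: none
Why: In this enantioselective Lewis-acid-catalysed Diels–Alder reaction the 2-siloxy group makes the substituted diene terminus the nucleophilic one, so it bonds to the enone β-carbon next to the gem-dimethyl group; suprafacial addition gives the cis ring fusion, the endo transition state with the "outside" chloroethyl group puts H-5 cis to H-4a and H-8a, and the chiral Lewis acid shields one enone face to set the absolute configuration.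

Step 4
Reactants: 6 (4aR,5S,8aS)-6-[(tert-butyldimethylsilyl)oxy]-5-(2-chloroethyl)-4,4-dimethyl-3,4,4a,5,8,8a-hexahydronaphthalen-1(2H)-one
Product: 7 tert-butyl{[(1S,4aS,8aS)-1-(2-chloroethyl)-8,8-dimethyl-5-methylidene-1,4,4a,5,6,7,8,8a-octahydronaphthalen-2-yl]oxy}dimethylsilane
Conditions: Tebbe reagent Cp2Ti(μ-CH2)(μ-Cl)AlMe2, pyridine (cat.), THF/toluene, −40 to 0 °C
Reagents that add atoms: Tebbe reagent (Cp drawn σ-bonded and the μ-chloro bridge drawn with formal charges), C[Al-]1(C)C[Ti]([Cl+]1)(C2C=CC=C2)C3C=CC=C3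
Why: The non-basic titanium methylidene (Tebbe olefination) should convert the enolisable ketone into the exocyclic methylene without epimerising the adjacent cis ring-fusion centre and without touching the silyl enol ether; no new stereocentre.

Step 5
Reactants: 7 tert-butyl{[(1S,4aS,8aS)-1-(2-chloroethyl)-8,8-dimethyl-5-methylidene-1,4,4a,5,6,7,8,8a-octahydronaphthalen-2-yl]oxy}dimethylsilane
Product: 8 (1S,4aS,8aS)-1-(2-chloroethyl)-8,8-dimethyl-5-methylidene-1,4,4a,5,6,7,8,8a-octahydronaphthalen-2-yl trifluoromethanesulfonate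
Conditions: CsF, PhNTf2, DME, 23 °C
Reagents that add atoms: N-phenylbis(trifluoromethanesulfonimide), FC(F)(F)S(=O)(=O)N(c1ccccc1)S(=O)(=O)C(F)(F)F
Why: Fluoride cleavage of the silyl enol ether in the presence of the triflating agent traps the enolate regiospecifically as the C2=C3 enol triflate, so the position of the future ring olefin is the one fixed by the cycloaddition; no stereocentre changes.

Step 6
Reactants: 8 (1S,4aS,8aS)-1-(2-chloroethyl)-8,8-dimethyl-5-methylidene-1,4,4a,5,6,7,8,8a-octahydronaphthalen-2-yl trifluoromethanesulfonate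
Product: 9 (1S,4aS,8aS)-1-(2-chloroethyl)-2,8,8-trimethyl-5-methylidene-1,4,4a,5,6,7,8,8a-octahydronaphthalene
Conditions: MeMgBr, Fe(acac)3 (5 mol%), THF/NMP, −30 °C
Reagents that add atoms: methylmagnesium bromide, C[Mg]Br
Why: Iron-catalysed Kumada-type cross-coupling of an alkenyl triflate with a methyl Grignard reagent should give the trisubstituted ring olefin while the primary chloride and the 1,1-disubstituted olefin stay untouched; no stereocentre changes.

Step 7
Reactants: 9 (1S,4aS,8aS)-1-(2-chloroethyl)-2,8,8-trimethyl-5-methylidene-1,4,4a,5,6,7,8,8a-octahydronaphthalene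
Product: 11 2-Dec-acetaldehyde, via iodide 10 (not isolated)
Conditions: NaI, NaHCO3, DMSO, 110 °C
Reagents that add atoms: dimethyl sulfoxide, CS(C)=O
Why: Finkelstein exchange followed in the same pot by Kornblum oxidation (alkoxysulfonium salt, loss of Me2S) should turn the primary chloride into the aldehyde without involving the stereocentres.

Step 8
Reactants: 12 (E)-geranylacetone
Product: 13 (5S,6S,9S)-5,6:9,10-diepoxy-6,10-dimethylundecan-2-one
Conditions: ent-Shi ketone (L-fructose series, 30 mol%), Oxone (2KHSO5·KHSO4·K2SO4), K2CO3, Bu4NHSO4, MeCN/CH2(OMe)2/aq. Na2B4O7 buffer (pH 10.5), 0 °C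
Reagents that add atoms: potassium peroxymonosulfate (active part of Oxone), [K+].[O-]S(=O)(=O)OO
Why: Shi asymmetric epoxidation (chiral dioxirane, spiro transition state) of both trisubstituted olefins should give the (S,S,S)-diepoxide by reagent control, which sets the future C3, C5a and C9a.

Step 9
Reactants: 13 (5S,6S,9S)-5,6:9,10-diepoxy-6,10-dimethylundecan-2-one; 11 2-Dec-acetaldehyde
Product: 17 (2E,7S,8S,11S)-1-Dec-7,8:11,12-diepoxy-8,12-dimethyltridec-2-en-4-one, via lithium enolate 14 (not isolated), via lithium aldolate 15 (not isolated), via mesylate 16 (not isolated)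
Conditions: LiN(i-Pr)2, THF, −78 °C; 11; MsCl, −78 to 0 °C; DBU, 23 °C
Reagents that add atoms: none
Why: In this directed aldol condensation the methyl ketone is deprotonated kinetically on the methyl side, the enolate is trapped by the aldehyde at −78 °C faster than it can open the γ,δ-epoxide, and mesylation with E1cB elimination should give the E enone, which removes the transient carbinol centre again.

Step 10
Reactants: 17 (2E,7S,8S,11S)-1-Dec-7,8:11,12-diepoxy-8,12-dimethyltridec-2-en-4-one
Product: 18 {[(7S,8S,11S)-1-Dec-7,8:11,12-diepoxy-8,12-dimethyltridec-3-en-4-yl]oxy}dimethyl(phenyl)silane (E/Z mixture)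
Conditions: [(Ph3P)CuH]6 (5 mol% Cu), PhMe2SiH, toluene, 0 to 23 °C
Reagents that add atoms: dimethyl(phenyl)silane, C[SiH](C)c1ccccc1
Why: Copper hydride-catalysed conjugate reduction (1,4-hydrosilylation) of the enone should give the regiodefined silyl enol ether and leave isolated olefins and epoxides alone; its geometry need not be controlled.

Step 11
Reactants: 18 {[(7S,8S,11S)-1-Dec-7,8:11,12-diepoxy-8,12-dimethyltridec-3-en-4-yl]oxy}dimethyl(phenyl)silane
Product: 20 (3S,5aS,6S,9aS)-6-(2-Dec-ethyl)-3-hydroxy-2,2,5a-trimethyl-3,4,5,5a,6,8,9,9a-octahydro-1-benzoxepin-7(2H)-one, via silyl ether 19 (not isolated)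
Conditions: TMSOTf, 2,6-di-tert-butyl-4-methylpyridine, CH2Cl2, −78 °C; then K2CO3, MeOH, 23 °C
Reagents that add atoms: none
Why: TMSOTf silylates the terminal epoxide, its tertiary carbon is attacked by the oxygen of the neighbouring epoxide to give a fused epoxonium ion, and the enol silane carbon opens this ion at its tertiary carbon (forming C5a–C6) with loss of the silyl group to leave the C7 ketone; the closest known reaction type is the Lewis-acid-promoted tandem oxa-/carbacyclisation of 1,5-diepoxides terminated by an enol silane, an epoxide-initiated cation–olefin cyclisation. The oxepane closes by endo opening of the terminal epoxide at its more substituted carbon (net 7-endo-tet once the C5a–O bond is cleaved), and the cyclohexane by 6-endo-tet opening of the epoxonium, which is 6-endo-trig with respect to the enol π bond. C5a is set by stereospecific inversion at the tertiary epoxide carbon, so the E-derived (S,S)-epoxide gives the trans ring fusion with the methyl group anti to H-9a, while C3 and C9a keep their Shi-derived configuration because their C–O bonds are not broken. C6 forms through a chair transition state and, being α to the new ketone, is equilibrated by K2CO3/MeOH to the equatorial side chain, so the E/Z mixture of 18 is of no consequence. The step needs endo opening of both epoxides and C-attack only after the epoxonium has formed; the cation-stabilising tertiary epoxide termini, the six-membered chair for C-attack and the non-nucleophilic pyridine buffer should secure this, and the two decalin olefins are too remote and too weakly nucleophilic to compete.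

Step 12
Reactants: 20 (3S,5aS,6S,9aS)-6-(2-Dec-ethyl)-3-hydroxy-2,2,5a-trimethyl-3,4,5,5a,6,8,9,9a-octahydro-1-benzoxepin-7(2H)-one
Product: 21 (3S,5aS,6R,9aS)-6-(2-Dec-ethyl)-2,2,5a-trimethyl-7-methylidenedecahydro-1-benzoxepin-3-ol
Conditions: Ph3PCH3Br, KOt-Bu (excess), toluene, 80 °C
Reagents that add atoms: methyltriphenylphosphonium bromide, C[P+](c1ccccc1)(c1ccccc1)c1ccccc1.[Br-]
Why: Wittig methylenation of the hindered cyclohexanone (the free alcohol carried as its alkoxide) should give the exocyclic olefin, and the basic medium can only hold C6 in its more stable equatorial configuration.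

Step 13
Reactants: 21 (3S,5aS,6R,9aS)-6-(2-Dec-ethyl)-2,2,5a-trimethyl-7-methylidenedecahydro-1-benzoxepin-3-ol
Product: 23 target, via bis-organomercurial 22 (not isolated)
Conditions: Hg(OAc)2 (2.2 equiv), THF/H2O (1:1), 0 to 23 °C; then aq. NaOH, NaBH4, 0 °C
Reagents that add atoms: water, O
Why: Oxymercuration–demercuration (Markovnikov hydration) should occur at the two 1,1-disubstituted olefins in preference to the hindered trisubstituted ring olefin; water should add to C7 from the face opposite the axial C5a methyl group (equatorial OH) and to C5′ from the convex face of the cis-decalin (OH cis to H-4a′ and H-8a′, hence unable to add across the ring olefin), which sets the last two stereocentres.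

**Compound list**

1 | 4-chlorobutanoyl chloride | O=C(Cl)CCCCl | starting material
2 | trimethyl(vinyl)silane | C=C[Si](C)(C)C | starting material
3 | 6-chlorohex-1-en-3-one | C=CC(=O)CCCCl | intermediate
4 | (Z)-tert-butyl[(6-chlorohexa-1,3-dien-3-yl)oxy]dimethylsilane | ClCC/C=C(\O[Si](C)(C)C(C)(C)C)C=C | intermediate
5 | 4,4-dimethylcyclohex-2-en-1-one | CC1(C)CCC(=O)C=C1 | starting material
6 | (4aR,5S,8aS)-6-[(tert-butyldimethylsilyl)oxy]-5-(2-chloroethyl)-4,4-dimethyl-3,4,4a,5,8,8a-hexahydronaphthalen-1(2H)-one (cis-fused; H-4a, H-5, H-8a on one face) | CC(C)(C)[Si](C)(C)OC1=CC[C@H]2[C@@H]([C@@H]1CCCl)C(C)(C)CCC2=O | intermediate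
7 | tert-butyl{[(1S,4aS,8aS)-1-(2-chloroethyl)-8,8-dimethyl-5-methylidene-1,4,4a,5,6,7,8,8a-octahydronaphthalen-2-yl]oxy}dimethylsilane | CC(C)(C)[Si](C)(C)OC1=CC[C@H]2[C@@H]([C@@H]1CCCl)C(C)(C)CCC2=C | intermediate
8 | (1S,4aS,8aS)-1-(2-chloroethyl)-8,8-dimethyl-5-methylidene-1,4,4a,5,6,7,8,8a-octahydronaphthalen-2-yl trifluoromethanesulfonate | FC(F)(F)S(=O)(=O)OC1=CC[C@H]2[C@@H]([C@@H]1CCCl)C(C)(C)CCC2=C | intermediate
9 | (1S,4aS,8aS)-1-(2-chloroethyl)-2,8,8-trimethyl-5-methylidene-1,4,4a,5,6,7,8,8a-octahydronaphthalene | CC1=CC[C@H]2[C@@H]([C@@H]1CCCl)C(C)(C)CCC2=C | intermediate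
10 | (1S,4aS,8aS)-1-(2-iodoethyl)-2,8,8-trimethyl-5-methylidene-1,4,4a,5,6,7,8,8a-octahydronaphthalene | CC1=CC[C@H]2[C@@H]([C@@H]1CCI)C(C)(C)CCC2=C | intermediate
11 | 2-[(1S,4aS,8aS)-2,8,8-trimethyl-5-methylidene-1,4,4a,5,6,7,8,8a-octahydronaphthalen-1-yl]acetaldehyde | CC1=CC[C@H]2[C@@H]([C@@H]1CC=O)C(C)(C)CCC2=C | intermediate
12 | (E)-geranylacetone, (5E)-6,10-dimethylundeca-5,9-dien-2-one | CC(C)=CCC/C(C)=C/CCC(C)=O | starting material
13 | (5S,6S,9S)-5,6:9,10-diepoxy-6,10-dimethylundecan-2-one | CC(=O)CC[C@@H]1O[C@@]1(C)CC[C@@H]1OC1(C)C | intermediate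
14 | lithium enolate of 13 on the methyl side | [Li+].[O-]C(=C)CC[C@@H]1O[C@@]1(C)CC[C@@H]1OC1(C)C | intermediate
15 | lithium (7S,8S,11S)-1-Dec-7,8:11,12-diepoxy-8,12-dimethyl-4-oxotridecan-2-olate (both C2 epimers) | CC1=CC[C@H]2[C@@H]([C@@H]1CC([O-])CC(=O)CC[C@@H]3O[C@@]3(C)CC[C@@H]4OC4(C)C)C(C)(C)CCC2=C.[Li+] | intermediate
16 | (7S,8S,11S)-1-Dec-7,8:11,12-diepoxy-8,12-dimethyl-4-oxotridecan-2-yl methanesulfonate (both C2 epimers) | CC1=CC[C@H]2[C@@H]([C@@H]1CC(OS(C)(=O)=O)CC(=O)CC[C@@H]3O[C@@]3(C)CC[C@@H]4OC4(C)C)C(C)(C)CCC2=C | intermediate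
17 | (2E,7S,8S,11S)-1-Dec-7,8:11,12-diepoxy-8,12-dimethyltridec-2-en-4-one | CC1=CC[C@H]2[C@@H]([C@@H]1C/C=C/C(=O)CC[C@@H]3O[C@@]3(C)CC[C@@H]4OC4(C)C)C(C)(C)CCC2=C | intermediate
18 | {[(7S,8S,11S)-1-Dec-7,8:11,12-diepoxy-8,12-dimethyltridec-3-en-4-yl]oxy}dimethyl(phenyl)silane (E/Z mixture) | CC1=CC[C@H]2[C@@H]([C@@H]1CCC=C(O[Si](C)(C)c3ccccc3)CC[C@@H]4O[C@@]4(C)CC[C@@H]5OC5(C)C)C(C)(C)CCC2=C | intermediate
19 | (3S,5aS,9aS)-6-(2-Dec-ethyl)-2,2,5a-trimethyl-3-[(trimethylsilyl)oxy]-3,4,5,5a,6,8,9,9a-octahydro-1-benzoxepin-7(2H)-one (C6 epimers before equilibration) | CC1=CC[C@H]2[C@@H]([C@@H]1CCC1[C@]3(C)CC[C@H](O[Si](C)(C)C)C(C)(C)O[C@H]3CCC1=O)C(C)(C)CCC2=C | intermediate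
20 | (3S,5aS,6S,9aS)-6-(2-Dec-ethyl)-3-hydroxy-2,2,5a-trimethyl-3,4,5,5a,6,8,9,9a-octahydro-1-benzoxepin-7(2H)-one (trans-fused; 5a-methyl anti to H-9a; side chain equatorial) | CC1=CC[C@H]2[C@@H]([C@@H]1CC[C@H]1[C@]3(C)CC[C@H](O)C(C)(C)O[C@H]3CCC1=O)C(C)(C)CCC2=C | intermediate
21 | (3S,5aS,6R,9aS)-6-(2-Dec-ethyl)-2,2,5a-trimethyl-7-methylidenedecahydro-1-benzoxepin-3-ol | CC1=CC[C@H]2[C@@H]([C@@H]1CC[C@H]1[C@]3(C)CC[C@H](O)C(C)(C)O[C@H]3CCC1=C)C(C)(C)CCC2=C | intermediate
22 | bis(acetoxymercuriomethyl) triol, i.e. 23 with HgOAc on each of the two carbinol methyl groups | CC1=CC[C@H]2[C@@H]([C@@H]1CC[C@H]1[C@]3(C)CC[C@H](O)C(C)(C)O[C@H]3CC[C@]1(C[Hg]OC(C)=O)O)C(C)(C)CC[C@]2(C[Hg]OC(C)=O)O | intermediate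
23 | (3S,5aS,6S,7S,9aS)-6-{2-[(1S,4aS,5S,8aR)-5-hydroxy-2,5,8,8-tetramethyl-1,4,4a,5,6,7,8,8a-octahydronaphthalen-1-yl]ethyl}-2,2,5a,7-tetramethyldecahydro-1-benzoxepine-3,7-diol | CC1=CC[C@H]2[C@@H]([C@@H]1CC[C@H]1[C@]3(C)CC[C@H](O)C(C)(C)O[C@H]3CC[C@]1(C)O)C(C)(C)CC[C@]2(C)O | target

**Step count and risks**

Total step count: 13. Longest linear sequence: 12 steps (steps 1–7 and 9–13); step 8 is the one-step side branch.

The three steps most likely to fail:

Step 3. The cycloaddition may be too slow at the congested β-carbon beside the gem-dimethyl group for the chiral Lewis acid to turn over, the enantiofacial discrimination may be poor, or the strong Lewis acid may desilylate or epimerise the adduct. The fallback sets out again from 4 and 5 and returns at 6. The cycloaddition is run without a chiral ligand under the stronger mixed Lewis acid AlBr3/AlMe3 (toluene/CH2Cl2, −5 °C), which should give 6 as a racemate, that is, together with its mirror image, the (4aS,5R,8aR)-adduct F1 in equal amount. Lithiated (S)-N,S-dimethyl-S-phenylsulfoximine (n-BuLi, THF, −78 °C) is then added to the ketone of both enantiomers, which should give two diastereomers: from 6 the β-hydroxysulfoximine F2 and from the mirror-image adduct the β-hydroxysulfoximine F3 as its diastereomer. F2 and F3 are separated by chromatography, and thermolysis of F2 (toluene, 110 °C) should release the sulfoximine and return enantiopure 6.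

Step 11. The enol silane may be protodesilylated by adventitious triflic acid before the epoxonium ion forms, the silylated terminal epoxide may rearrange by hydride shift, or the internal epoxide may be opened on its own. The fallback sets out from 18 and returns at 21, bypassing step 12; it replaces the acid-labile enol silane by an allylsilane terminator. MeLi (THF, 0 °C) liberates the lithium enolate of 18, which is trapped with PhNTf2 to give the (Z)-enol triflate F4 after the E isomer has been removed by chromatography. Kumada coupling of F4 with Me3SiCH2MgCl and Pd(PPh3)4 should give, with retention of the olefin geometry, the (Z)-allylsilane F5 as the cyclisation substrate. When F5 is put through the same TMSOTf/2,6-di-tert-butyl-4-methylpyridine cascade, now ended by loss of the allylic silyl group, it should give the silyl ether F6 (the trimethylsilyl ether of 21), and K2CO3 in MeOH converts F6 to 21. In this variant C6 is fixed by the olefin geometry and the chair transition state instead of by equilibration.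

Step 13. Mercuration of the trisubstituted ring olefin may compete, the more hindered C7 methylene may react incompletely, deoxymercuration may reverse the addition during reduction, or facial selectivity at C5′ may be insufficient. The fallback goes from 21 directly to 23 and makes no new compound: a radical Mukaiyama hydration (Co(acac)2 cat., PhSiH3, O2, THF/i-PrOH, 0 °C; then PPh3). Here hydrogen-atom transfer from the cobalt hydride, which is fastest for 1,1-disubstituted olefins, replaces the ionic mercurinium pathway, and oxygen should trap each tertiary radical from the same less hindered faces.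

**Further compounds**

F1 | step 3 | (4aS,5R,8aR)-6-[(tert-butyldimethylsilyl)oxy]-5-(2-chloroethyl)-4,4-dimethyl-3,4,4a,5,8,8a-hexahydronaphthalen-1(2H)-one (mirror image of 6) | CC(C)(C)[Si](C)(C)OC1=CC[C@@H]2[C@H]([C@H]1CCCl)C(C)(C)CCC2=O
F2 | step 3 | β-hydroxysulfoximine of 6: 1-{[(S)-N-methyl-S-phenylsulfonimidoyl]methyl} tertiary alcohol, CH2S group on the convex face | CC(C)(C)[Si](C)(C)OC1=CC[C@H]2[C@@H]([C@@H]1CCCl)C(C)(C)CC[C@]2(O)C[S@@](=O)(=NC)c1ccccc1
F3 | step 3 | β-hydroxysulfoximine of the mirror-image adduct F1 with the same (S)-sulfoximine (diastereomer of F2) | CC(C)(C)[Si](C)(C)OC1=CC[C@@H]2[C@H]([C@H]1CCCl)C(C)(C)CC[C@@]2(O)C[S@@](=O)(=NC)c1ccccc1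
F4 | step 11 | (3Z,7S,8S,11S)-1-Dec-7,8:11,12-diepoxy-8,12-dimethyltridec-3-en-4-yl trifluoromethanesulfonate | CC1=CC[C@H]2[C@@H]([C@@H]1CC/C=C(\OS(=O)(=O)C(F)(F)F)CC[C@@H]3O[C@@]3(C)CC[C@@H]4OC4(C)C)C(C)(C)CCC2=C
F5 | step 11 | {(2Z)-2-[(3S,4S,7S)-3,4:7,8-diepoxy-4,8-dimethylnonyl]-5-Dec-pent-2-en-1-yl}trimethylsilane | CC1=CC[C@H]2[C@@H]([C@@H]1CC/C=C(\C[Si](C)(C)C)CC[C@@H]3O[C@@]3(C)CC[C@@H]4OC4(C)C)C(C)(C)CCC2=C
F6 | step 11 | trimethylsilyl ether of 21 | CC1=CC[C@H]2[C@@H]([C@@H]1CC[C@H]1[C@]3(C)CC[C@H](O[Si](C)(C)C)C(C)(C)O[C@H]3CCC1=C)C(C)(C)CCC2=C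
F0 | step 13 | none | none
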